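The route disconnects ring C of the luteolin unit at O1''–C8a'', C4''–C4a'' and O1''–C2''. In that unit ring A carries the pyranone oxygen (on C8a'') and the carbonyl carbon (on C4a'') at adjacent atoms, between the C5'' oxygen and the C8'' biaryl carbon; this is the pattern left when a 3-alkoxyaryne inserts into a C–O bond. One operation therefore generates the C4a''–C8a'' aryne with fluoride, inserts it into the carboxyl C–O bond of an arylpropiolic acid and closes the resulting hydroxyaryl ynone to the flavone. The precursor is an ortho-silylaryl triflate on a dimethoxybenzene ring that already carries apigenin trimethyl ether through the C8–C8'' bond.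

Key step: step 6

Remark: the target as drawn fixes no configuration at the hindered C8–C8'' axis, so the route gives the racemic atropisomer mixture; unprimed and single-primed locants belong to the apigenin unit, double- and triple-primed locants to the luteolin unit; salts of numbered compounds that are only protonated on work-up carry no number of their own.

Step 1
Reactants: 1 3,5-dimethoxyphenol
Product: 2 3,5-dimethoxyphenyl N-isopropylcarbamate
Conditions: i-PrNCO, Et3N (cat.), CH2Cl2, rt
Reagents that add atoms: isopropyl isocyanate, CC(C)N=C=O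
Why: Base-catalysed addition of the phenol to the isocyanate (carbamoylation) should give the N–H carbamate, which serves as a strong ortho-directing group and as a phenol mask that mild E1cB cleavage can remove later.

Step 2
Reactants: 3 5,7,4'-trimethoxyflavone
Product: 4 8-iodo-5,7,4'-trimethoxyflavone
Conditions: I2, CF3CO2Ag, CH2Cl2, 0 °C to rt
Reagents that add atoms: iodine, II
Why: Electrophilic aromatic iodination of a fully methylated 5,7-dioxygenated ring A should go to C8 (para to the 5-methoxy group, ortho to O1 and the 7-methoxy group), the usual site in 5,7-dimethoxyflavones, while the anisyl ring and C3 are much less reactive toward the silver-activated iodine.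

Step 3
Reactants: 2 3,5-dimethoxyphenyl N-isopropylcarbamate; 4 8-iodo-5,7,4'-trimethoxyflavone
Product: 11 3,5-dimethoxy-2-(5,7,4'-trimethoxyflavon-8-yl)-6-(trimethylsilyl)phenyl N-isopropylcarbamate, via N-silyl carbamate 5 (not isolated), via aryllithium 6 (not isolated), via N-silyl C-silyl carbamate 7 (not isolated), via silylated aryllithium 8 (not isolated), via arylzinc chloride 9 (not isolated), via N-silyl biaryl carbamate 10 (not isolated)
Conditions: TMSOTf, TMEDA, Et2O, 0 °C to rt; n-BuLi (2 equiv), TMEDA, −78 °C; TMSCl (1.05 equiv), −78 °C to rt; volatiles removed in vacuo, fresh Et2O; n-BuLi (1.1 equiv), TMEDA, −78 °C; ZnCl2, THF, −78 °C to rt; 4, Pd2(dba)3 (cat.), RuPhos, THF/NMP, 70 °C; aq. NH4Cl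
Reagents that add atoms: chlorotrimethylsilane, C[Si](C)(C)Cl
Why: Two directed ortho-metalations on one transiently N-silylated carbamate followed by Negishi cross-coupling, in which the carbamate steers the first lithiation to C2 (between carbamate and methoxy, in preference to C4 between the two methoxy groups) for trapping by TMSCl, the N-silyl group stays on so that the second lithiation can only take the remaining carbamate-flanked site C6, surplus chlorosilane is stripped before that lithiation, the arylzinc tolerates the flavone carbonyl and is free of the rapid protodeboronation of a 2,6-dioxygenated arylboronic acid, the bulky electron-rich RuPhos ligand is suited to tetra-ortho-substituted biaryls, and neutral aqueous work-up should remove only the N-silyl group.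

Step 4
Reactants: 11 3,5-dimethoxy-2-(5,7,4'-trimethoxyflavon-8-yl)-6-(trimethylsilyl)phenyl N-isopropylcarbamate
Product: 13 3,5-dimethoxy-2-(5,7,4'-trimethoxyflavon-8-yl)-6-(trimethylsilyl)phenyl trifluoromethanesulfonate, via biaryl phenol 12 (not isolated)
Conditions: Et2NH, DBU, MeCN, 40 °C; then PhNTf2, 40 °C
Reagents that add atoms: N-phenylbis(trifluoromethanesulfonimide), O=S(=O)(N(c1ccccc1)S(=O)(=O)C(F)(F)F)C(F)(F)F
Why: E1cB cleavage of the N–H carbamate (DBU deprotonates nitrogen, isopropyl isocyanate leaves and is scavenged by Et2NH) should free the phenoxide without touching the aryl–silicon bond or the flavone, and O-sulfonylation with PhNTf2 in the same flask should give the ortho-silylaryl triflate.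

Step 5
Reactants: 14 4-ethynyl-1,2-dimethoxybenzene
Product: 16 3-(3,4-dimethoxyphenyl)propiolic acid, via lithium acetylide 15 (not isolated)
Conditions: n-BuLi, THF, −78 °C; CO2, −78 °C to rt; aq. HCl
Reagents that add atoms: carbon dioxide, O=C=O
Why: Deprotonation of the terminal alkyne and carboxylation of the lithium acetylide with CO2 is a standard preparation of arylpropiolic acids.

Step 6
Reactants: 13 3,5-dimethoxy-2-(5,7,4'-trimethoxyflavon-8-yl)-6-(trimethylsilyl)phenyl trifluoromethanesulfonate; 16 3-(3,4-dimethoxyphenyl)propiolic acid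
Product: 19 5,7,4'-trimethoxyflavone-(8→8'')-5'',7'',3''',4'''-tetramethoxyflavone (hepta-O-methyl ether of 20), via aryne 17 (not isolated), via hydroxyaryl ynone 18 (not isolated)
Conditions: CsF (4 equiv), 16 (1.2 equiv), THF, 125 °C, sealed tube
Reagents that add atoms: none
Why: Fluoride attacks silicon and expels triflate to give aryne 17 across C4a''–C8a''; the carboxylate of 16 adds through oxygen at C8a'', the C4a'' carbanion attacks the ester carbonyl through a four-membered transition state so that the alkynoyl group moves from oxygen to carbon (forming O1''–C8a'' and C4''–C4a''), and the phenoxide of ynone 18 then adds to the triple bond (forming O1''–C2''), the acid proton ending at C3''. The closest known reaction type is the insertion of arynes into the C–O bond of carboxylic acids to give ortho-hydroxyaryl ketones, which with arylpropiolic acids is known to run on to flavones. Ring C closes in the 6-endo-dig mode by oxa-Michael addition, favoured over 5-exo-dig closure because the ynone is polarized toward attack at its β-carbon. No stereocenter is formed. The step needs the oxygen nucleophile at C8a'' and not at C4a'': the C5'' methoxy group beside the triple bond withdraws inductively, so attack at the remote carbon places the developing charge at C4a'' next to the C–O bond, a preference expected to outweigh the shielding of C8a'' by the C8'' flavonyl group. It also needs acyl transfer to outrun protonation of the aryl anion, which the high temperature, the aprotic medium and the near-stoichiometric amount of acid are chosen to secure, and the methylated apigenin unit should be inert to fluoride and to the aryne.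

Step 7
Reactants: 19 5,7,4'-trimethoxyflavone-(8→8'')-5'',7'',3''',4'''-tetramethoxyflavone
Product: 20 apigenin-(8→8'')-luteolin, 8-[2-(3,4-dihydroxyphenyl)-5,7-dihydroxy-4-oxo-4H-chromen-8-yl]-5,7-dihydroxy-2-(4-hydroxyphenyl)-4H-chromen-4-one
Conditions: BBr3 (excess), CH2Cl2, −78 °C to 40 °C; MeOH, then H2O
Reagents that add atoms: none
Why: Lewis-acid ether cleavage (BBr3 demethylation) should remove all seven methyl groups, the two peri 5-methoxy groups fastest through chelation to the carbonyls, and anhydrous conditions at or below 40 °C avoid the ring-opening isomerisation of 8-linked units (Wessely–Moser rearrangement) that hot protic acids can cause.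

Compound list
1 | 3,5-dimethoxyphenol | COc1cc(O)cc(OC)c1 | starting material
2 | 3,5-dimethoxyphenyl N-isopropylcarbamate | CC(C)NC(=O)Oc1cc(OC)cc(OC)c1 | intermediate
3 | 5,7,4'-trimethoxyflavone | O=c1cc(-c2ccc(OC)cc2)oc2cc(OC)cc(OC)c12 | starting material
4 | 8-iodo-5,7,4'-trimethoxyflavone | O=c1cc(-c2ccc(OC)cc2)oc2c(I)c(OC)cc(OC)c12 | intermediate
5 | 3,5-dimethoxyphenyl N-isopropyl-N-(trimethylsilyl)carbamate (formed in the flask) | CC(C)N([Si](C)(C)C)C(=O)Oc1cc(OC)cc(OC)c1 | intermediate
6 | [2-(N-isopropyl-N-trimethylsilylcarbamoyloxy)-4,6-dimethoxyphenyl]lithium (formed in the flask) | CC(C)N([Si](C)(C)C)C(=O)Oc1cc(OC)cc(OC)c1[Li] | intermediate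
7 | 3,5-dimethoxy-2-(trimethylsilyl)phenyl N-isopropyl-N-(trimethylsilyl)carbamate (formed in the flask) | CC(C)N([Si](C)(C)C)C(=O)Oc1cc(OC)cc(OC)c1[Si](C)(C)C | intermediate
8 | [2-(N-isopropyl-N-trimethylsilylcarbamoyloxy)-4,6-dimethoxy-3-(trimethylsilyl)phenyl]lithium (formed in the flask) | CC(C)N([Si](C)(C)C)C(=O)Oc1c([Li])c(OC)cc(OC)c1[Si](C)(C)C | intermediate
9 | [2-(N-isopropyl-N-trimethylsilylcarbamoyloxy)-4,6-dimethoxy-3-(trimethylsilyl)phenyl]zinc chloride (formed in the flask) | CC(C)N([Si](C)(C)C)C(=O)Oc1c([Zn]Cl)c(OC)cc(OC)c1[Si](C)(C)C | intermediate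
10 | 3,5-dimethoxy-2-(5,7,4'-trimethoxyflavon-8-yl)-6-(trimethylsilyl)phenyl N-isopropyl-N-(trimethylsilyl)carbamate (formed in the flask) | O=c1cc(-c2ccc(OC)cc2)oc2c(-c3c(OC)cc(OC)c([Si](C)(C)C)c3OC(=O)N(C(C)C)[Si](C)(C)C)c(OC)cc(OC)c12 | intermediate
11 | 3,5-dimethoxy-2-(5,7,4'-trimethoxyflavon-8-yl)-6-(trimethylsilyl)phenyl N-isopropylcarbamate | O=c1cc(-c2ccc(OC)cc2)oc2c(-c3c(OC)cc(OC)c([Si](C)(C)C)c3OC(=O)NC(C)C)c(OC)cc(OC)c12 | intermediate
12 | 3,5-dimethoxy-2-(5,7,4'-trimethoxyflavon-8-yl)-6-(trimethylsilyl)phenol (formed in the flask) | O=c1cc(-c2ccc(OC)cc2)oc2c(-c3c(OC)cc(OC)c([Si](C)(C)C)c3O)c(OC)cc(OC)c12 | intermediate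
13 | 3,5-dimethoxy-2-(5,7,4'-trimethoxyflavon-8-yl)-6-(trimethylsilyl)phenyl trifluoromethanesulfonate | O=c1cc(-c2ccc(OC)cc2)oc2c(-c3c(OC)cc(OC)c([Si](C)(C)C)c3OS(=O)(=O)C(F)(F)F)c(OC)cc(OC)c12 | intermediate
14 | 4-ethynyl-1,2-dimethoxybenzene | C#Cc1ccc(OC)c(OC)c1 | starting material
15 | lithium (3,4-dimethoxyphenyl)acetylide (formed in the flask) | [Li]C#Cc1ccc(OC)c(OC)c1 | intermediate
16 | 3-(3,4-dimethoxyphenyl)propiolic acid | OC(=O)C#Cc1ccc(OC)c(OC)c1 | intermediate
17 | 3,5-dimethoxy-6-(5,7,4'-trimethoxyflavon-8-yl)-1,2-didehydrobenzene, the C4a''–C8a'' aryne (formed in the flask) | O=c1cc(-c2ccc(OC)cc2)oc2c(C3=C(OC)C=C(OC)C#C3)c(OC)cc(OC)c12 | intermediate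
18 | 1-[2-hydroxy-4,6-dimethoxy-3-(5,7,4'-trimethoxyflavon-8-yl)phenyl]-3-(3,4-dimethoxyphenyl)prop-2-yn-1-one (formed in the flask) | O=c1cc(-c2ccc(OC)cc2)oc2c(-c3c(OC)cc(OC)c(C(=O)C#Cc4ccc(OC)c(OC)c4)c3O)c(OC)cc(OC)c12 | intermediate
19 | 5,7,4'-trimethoxyflavone-(8→8'')-5'',7'',3''',4'''-tetramethoxyflavone (hepta-O-methyl ether of 20) | O=c1cc(-c2ccc(OC)cc2)oc2c(-c3c(OC)cc(OC)c4c(=O)cc(-c5ccc(OC)c(OC)c5)oc34)c(OC)cc(OC)c12 | intermediate
20 | apigenin-(8→8'')-luteolin, no stereocenter, axis unspecified | O=c1cc(-c2ccc(O)cc2)oc2c(-c3c(O)cc(O)c4c(=O)cc(-c5ccc(O)c(O)c5)oc34)c(O)cc(O)c12 | target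

Total step count: 7
Longest linear sequence: 5 steps (steps 1, 3, 4, 6 and 7)

Steps most likely to fail

Step 6. The aryl anion may be protonated before the acyl group migrates, so that the reaction stops at O-arylation. The carboxylate may also add at the wrong aryne carbon because C8a'' is crowded, or the propiolic acid may decarboxylate at the temperature needed. The fallback avoids the aryne altogether; it sets out from compound 11 and returns at compound 19. Ipso-iododesilylation of 11 (ICl, CH2Cl2, −78 °C) should replace silicon at C4a'' by iodine and give 6-iodo-3,5-dimethoxy-2-(5,7,4'-trimethoxyflavon-8-yl)phenyl N-isopropylcarbamate F1. E1cB cleavage of the carbamate (Et2NH, DBU, MeCN, 40 °C) should then free 6-iodo-3,5-dimethoxy-2-(5,7,4'-trimethoxyflavon-8-yl)phenol F2. Carbonylative Sonogashira coupling of F2 with alkyne 14 (PdCl2(PPh3)2 cat., CO 1 atm, Et2NH, DMF, 80 °C), a known flavone annulation of ortho-iodophenols, should pass through the same ynone 18 and close to 19. In this variant C4'' comes from carbon monoxide and O1'' is the original phenol oxygen.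

Step 3. Reductive elimination across a tetra-ortho-substituted axis may be too slow, so that the arylzinc is only protonated or homocoupled. Chlorosilane carried into the second metalation, or lithiation between the two methoxy groups, would also feed by-products into the coupling. The fallback separates the double metalation from the biaryl coupling and uses a Suzuki–Miyaura coupling of isolated partners; it sets out from compounds 2 and 4 and returns at compound 11. Carbamate 2 is taken through the N-silylation and both metalations of step 3 as far as aryllithium 8, which is quenched with I2 in place of ZnCl2. This gives 2-iodo-3,5-dimethoxy-6-(trimethylsilyl)phenyl N-isopropyl-N-(trimethylsilyl)carbamate F3 in the flask and, after aqueous work-up, 2-iodo-3,5-dimethoxy-6-(trimethylsilyl)phenyl N-isopropylcarbamate F4, which can be purified before the flavone is committed. Miyaura borylation of 4 (B2pin2, PdCl2(dppf), KOAc, dioxane, 90 °C) gives 5,7,4'-trimethoxy-8-(4,4,5,5-tetramethyl-1,3,2-dioxaborolan-2-yl)flavone F5. Coupling of F4 with F5 (Pd(OAc)2, SPhos, anhydrous K3PO4, toluene, 90 °C) should give 11. Any phenol 12 formed by early loss of the carbamate would enter step 4 at the sulfonylation stage.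

Step 4. O-Sulfonylation of a phenoxide buried between the silyl group and the flavonyl group may be slow. That would leave time for loss of silicon from the phenoxide or for amine addition to the pyranone. The fallback moves the triflation ahead of the biaryl coupling; it sets out from compounds 2 and 4 and returns at compound 13. 2-Iodo-3,5-dimethoxy-6-(trimethylsilyl)phenyl N-isopropylcarbamate F4 and 5,7,4'-trimethoxy-8-(4,4,5,5-tetramethyl-1,3,2-dioxaborolan-2-yl)flavone F5 are prepared as in the fallback to step 3. F4 is cleaved with Et2NH and DBU in MeCN to 2-iodo-3,5-dimethoxy-6-(trimethylsilyl)phenol F6, which is sulfonylated in the same flask with PhNTf2 to 2-iodo-3,5-dimethoxy-6-(trimethylsilyl)phenyl trifluoromethanesulfonate F7. A fluoride-free Suzuki–Miyaura coupling of F7 with F5 (Pd(OAc)2, SPhos, anhydrous K3PO4, toluene, 70 °C) should be selective for the carbon–iodine bond over the shielded triflate and give 13.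

Further compounds
F1 | step 6 | 6-iodo-3,5-dimethoxy-2-(5,7,4'-trimethoxyflavon-8-yl)phenyl N-isopropylcarbamate | O=c1cc(-c2ccc(OC)cc2)oc2c(-c3c(OC)cc(OC)c(I)c3OC(=O)NC(C)C)c(OC)cc(OC)c12
F2 | step 6 | 6-iodo-3,5-dimethoxy-2-(5,7,4'-trimethoxyflavon-8-yl)phenol | O=c1cc(-c2ccc(OC)cc2)oc2c(-c3c(OC)cc(OC)c(I)c3O)c(OC)cc(OC)c12
F3 | step 3 | 2-iodo-3,5-dimethoxy-6-(trimethylsilyl)phenyl N-isopropyl-N-(trimethylsilyl)carbamate | CC(C)N([Si](C)(C)C)C(=O)Oc1c(I)c(OC)cc(OC)c1[Si](C)(C)C
F4 | step 3 | 2-iodo-3,5-dimethoxy-6-(trimethylsilyl)phenyl N-isopropylcarbamate | CC(C)NC(=O)Oc1c(I)c(OC)cc(OC)c1[Si](C)(C)C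
F5 | step 3 | 5,7,4'-trimethoxy-8-(4,4,5,5-tetramethyl-1,3,2-dioxaborolan-2-yl)flavone | O=c1cc(-c2ccc(OC)cc2)oc2c(B3OC(C)(C)C(C)(C)O3)c(OC)cc(OC)c12
F6 | step 4 | 2-iodo-3,5-dimethoxy-6-(trimethylsilyl)phenol | Oc1c(I)c(OC)cc(OC)c1[Si](C)(C)C
F7 | step 4 | 2-iodo-3,5-dimethoxy-6-(trimethylsilyl)phenyl trifluoromethanesulfonate | O=S(=O)(Oc1c(I)c(OC)cc(OC)c1[Si](C)(C)C)C(F)(F)F
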